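**Strategy.** Everything rests on opening the pyrrole ring of the 6-bromoindole at C3–C3a and N1–C2. The C6 bromine lies para to C3a and meta to C7a, which is the pattern of 5-bromo-2-iodoaniline, while C2 and C3 correspond to an alkyne whose C3 carbon already carries imidazole C4. A single Larock heteroannulation therefore forms both bonds, closes the pyrrole ring and places the imidazolyl group at C3, with a removable silyl group at C2 and the bromine untouched. The alkyne partner is a 2-(indol-3-yl)imidazole, SEM-protected on both nitrogens, with a (trimethylsilyl)ethynyl group at imidazole C4, made from indole-3-carbaldehyde by imidazole condensation, iodination and Sonogashira coupling.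

Key step: step 6

Remark: the imidazole N–H of the target is tautomeric, so either SEM regioisomer of the imidazole would converge on the same product; the 1-SEM-4-substituted isomer, expected from alkylation at the nitrogen remote from iodine, is the one numbered. SEM = [2-(trimethylsilyl)ethoxy]methyl.

**Step 1**
Reactants: 1 indole-3-carbaldehyde; 2 glyoxal (40% aqueous solution)
Product: 3 2-(1H-indol-3-yl)-1H-imidazole
Conditions: 2 (1.5 equiv), 28% aq. NH3 (excess), EtOH, 0 °C to rt, 48–72 h
Reagents that add atoms: ammonia, N
Why: Debus–Radziszewski imidazole synthesis, in which ammonia turns glyoxal into its diimine and the aldehyde into an aldimine, and these condense with loss of water so that the aldehyde carbon becomes imidazole C2; the vinylogous-amide character of 1 should slow the condensation but not block it.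

**Step 2**
Reactants: 3 2-(1H-indol-3-yl)-1H-imidazole
Product: 4 4,5-diiodo-2-(1H-indol-3-yl)-1H-imidazole
Conditions: I2 (2.1 equiv), KI, 2 M aq. NaOH, dioxane, 0 °C to rt; AcOH to pH 7, aq. Na2S2O3 wash
Reagents that add atoms: iodine, II
Why: Electrophilic iodination of the imidazolide anion, which aqueous hydroxide generates while the less acidic indole N–H stays largely protonated, so both free imidazole carbons should be iodinated before the C3-blocked indole reacts.

**Step 3**
Reactants: 4 4,5-diiodo-2-(1H-indol-3-yl)-1H-imidazole
Product: 5 4-iodo-2-(1H-indol-3-yl)-1H-imidazole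
Conditions: Na2SO3 (8 equiv), EtOH/H2O (1:2), reflux, 24 h
Reagents that add atoms: none
Why: Sulfite-mediated reductive mono-deiodination of a 4,5-diiodoimidazole (iodophilic attack of sulfite on one C–I bond), which should stop at the mono-iodide because the second iodine is far less activated, and which gives one product because the two positions are tautomerically equivalent.

**Step 4**
Reactants: 5 4-iodo-2-(1H-indol-3-yl)-1H-imidazole
Product: 6 4-iodo-1-SEM-2-(1-SEM-1H-indol-3-yl)-1H-imidazole
Conditions: NaH (2.5 equiv), DMF, 0 °C; SEMCl (2.3 equiv), 0 °C to rt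
Reagents that add atoms: 2-(trimethylsilyl)ethoxymethyl chloride (SEMCl), C[Si](C)(C)CCOCCl
Why: Double N-alkylation of the sodium indolide and imidazolide by the chloromethyl ether, in which the imidazole should react at the nitrogen remote from the bulky, electron-withdrawing iodine to give the 4-iodo isomer.

**Step 5**
Reactants: 6 4-iodo-1-SEM-2-(1-SEM-1H-indol-3-yl)-1H-imidazole; 7 trimethylsilylacetylene
Product: 8 1-SEM-2-(1-SEM-1H-indol-3-yl)-4-[(trimethylsilyl)ethynyl]-1H-imidazole
Conditions: 7 (1.5 equiv), Pd(PPh3)2Cl2 (5 mol%), CuI (10 mol%), Et3N, THF, 50 °C, degassed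
Reagents that add atoms: none
Why: Sonogashira coupling, in which zerovalent palladium inserts into the imidazole C4–I bond and the copper acetylide of 7 transmetalates, while the amine base is too mild to cleave the alkynyl C–Si bond and the SEM groups keep both azole nitrogens inert.

**Step 6**
Reactants: 8 1-SEM-2-(1-SEM-1H-indol-3-yl)-4-[(trimethylsilyl)ethynyl]-1H-imidazole; 9 5-bromo-2-iodoaniline
Product: 10 6-bromo-3-[1-SEM-2-(1-SEM-1H-indol-3-yl)-1H-imidazol-4-yl]-2-(trimethylsilyl)-1H-indole
Conditions: 9 (1.3 equiv), Pd(OAc)2 (10 mol%), LiCl (1.0 equiv), anhydrous K2CO3 (3.0 equiv), dry DMF, 100 °C, argon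
Reagents that add atoms: none
Why: Pd(OAc)2 is reduced in the flask to zerovalent palladium, which inserts into the C–I bond of 9; the arylpalladium halide adds syn across alkyne 8 with the aryl carbon (future C3a) bonding to the imidazole-bearing carbon (future C3) and palladium taking the silyl-bearing carbon (future C2), after which the aniline nitrogen displaces halide on divalent palladium, carbonate removes the proton, and C–N reductive elimination forms N1–C2 and returns zerovalent palladium. The closest known reaction is the Larock indole synthesis of 2-iodoanilines with aryl(trimethylsilyl)acetylenes, which gives 3-aryl-2-silylindoles. The pyrrole ring is closed as a formal [3+2] heteroannulation, C3–C3a by intermolecular carbopalladation and N1–C2 by reductive elimination from a six-membered azapalladacycle. No stereocentre is created. Regiocontrol comes from the Me3Si group, which as the larger alkyne substituent avoids the short forming C–C bond and ends beside the longer C–Pd bond, hence at C2. Chemoselectivity for C–I over C–Br comes from the weaker C–I bond and the phosphine-free catalyst, and the SEM groups keep both azole nitrogens from being deprotonated or arylated.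

**Step 7**
Reactants: 10 6-bromo-3-[1-SEM-2-(1-SEM-1H-indol-3-yl)-1H-imidazol-4-yl]-2-(trimethylsilyl)-1H-indole
Product: 12 nortopsentin C (6-bromo-3-[2-(1H-indol-3-yl)-1H-imidazol-4-yl]-1H-indole), via bis(hydroxymethyl) hemiaminal 11 (not isolated)
Conditions: CF3CO2H/CH2Cl2 (1:1), H2O (5 equiv), rt; evaporate; ethylenediamine (10 equiv), MeOH, rt
Reagents that add atoms: none
Why: Acid-mediated protodesilylation by ipso-protonation at indole C2 (cation stabilised by the β-silicon and the ring nitrogen) together with acidolysis of both N,O-acetals to N-hydroxymethyl hemiaminals, which ethylenediamine then collapses by taking up formaldehyde as imidazolidine; the aryl bromide and the three heterocycles should be inert to both stages.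

**Compound list**
1 | 1H-indole-3-carbaldehyde | O=Cc1c[nH]c2ccccc12 | starting material
2 | glyoxal (ethanedial) | O=CC=O | starting material
3 | 2-(1H-indol-3-yl)-1H-imidazole | c1c[nH]c(n1)-c1c[nH]c2ccccc12 | intermediate
4 | 4,5-diiodo-2-(1H-indol-3-yl)-1H-imidazole | Ic1nc([nH]c1I)-c1c[nH]c2ccccc12 | intermediate
5 | 4-iodo-2-(1H-indol-3-yl)-1H-imidazole | Ic1c[nH]c(n1)-c1c[nH]c2ccccc12 | intermediate
6 | 4-iodo-1-{[2-(trimethylsilyl)ethoxy]methyl}-2-(1-{[2-(trimethylsilyl)ethoxy]methyl}-1H-indol-3-yl)-1H-imidazole | Ic1cn(COCC[Si](C)(C)C)c(n1)-c1cn(COCC[Si](C)(C)C)c2ccccc12 | intermediate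
7 | trimethylsilylacetylene | C#C[Si](C)(C)C | starting material
8 | 1-SEM-2-(1-SEM-1H-indol-3-yl)-4-[(trimethylsilyl)ethynyl]-1H-imidazole | C[Si](C)(C)C#Cc1cn(COCC[Si](C)(C)C)c(n1)-c1cn(COCC[Si](C)(C)C)c2ccccc12 | intermediate
9 | 5-bromo-2-iodoaniline | Nc1cc(Br)ccc1I | starting material
10 | 6-bromo-3-[1-SEM-2-(1-SEM-1H-indol-3-yl)-1H-imidazol-4-yl]-2-(trimethylsilyl)-1H-indole | C[Si](C)(C)c1[nH]c2cc(Br)ccc2c1-c1cn(COCC[Si](C)(C)C)c(n1)-c1cn(COCC[Si](C)(C)C)c2ccccc12 | intermediate
11 | {3-[4-(6-bromo-1H-indol-3-yl)-1-(hydroxymethyl)-1H-imidazol-2-yl]-1H-indol-1-yl}methanol | OCn1cc(nc1-c1cn(CO)c2ccccc12)-c1c[nH]c2cc(Br)ccc12 | intermediate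
12 | nortopsentin C, 6-bromo-3-[2-(1H-indol-3-yl)-1H-imidazol-4-yl]-1H-indole | Brc1ccc2c(-c3c[nH]c(-c4c[nH]c5ccccc45)n3)c[nH]c2c1 | target

**Step count.** Total: 7 steps. Longest linear sequence: 7 steps (1 to 12); compounds 2, 7 and 9 are purchased and enter directly.

**Steps most likely to fail**

Step 6 (key step). The alkynyl C–Si bond may be cleaved by carbonate in hot DMF before carbopalladation, which would remove the regiocontrol. Palladium may also begin to insert into the C–Br bond once the iodide is consumed, giving oligomers, and the imidazole N3 may bind and slow the catalyst. The fallback gives up the annulation and joins the two halves by Suzuki–Miyaura coupling, setting out from iodide 6. The boron partner would be made from 6-bromo-1H-indole F1. N-silylation (NaH, i-Pr3SiCl, THF) should give 6-bromo-1-(triisopropylsilyl)indole F2. C–H borylation, steered to C3 by the bulky N-silyl group (B2pin2, [Ir(OMe)(cod)]2, 4,4'-di-tert-butyl-2,2'-bipyridine, THF, 60 °C), should give 6-bromo-3-(4,4,5,5-tetramethyl-1,3,2-dioxaborolan-2-yl)-1-(triisopropylsilyl)indole F3. Coupling of F3 with 6 (Pd(PPh3)4, aq. Na2CO3, DME, 80 °C), where the imidazolyl C–I bond should react ahead of the aryl C–Br bond, should give 6-bromo-3-[1-SEM-2-(1-SEM-1H-indol-3-yl)-1H-imidazol-4-yl]-1-(triisopropylsilyl)indole F4. Bu4NF with ethylenediamine in DMF at 80 °C should then remove the N-silyl group and both SEM groups, and the route is rejoined at 12.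

Step 1. Imine formation at the deactivated, vinylogous-amide carbonyl may be too slow to compete with self-condensation of glyoxal and ammonia, so that conversion stalls. The fallback builds the ring in two stages from 1. Condensation with ethylenediamine and oxidation of the resulting aminal in the same flask (I2, K2CO3, t-BuOH, 70 °C) should give 2-(1H-indol-3-yl)-4,5-dihydro-1H-imidazole F5. Dehydrogenation with activated MnO2 in refluxing dioxane should then give 3, where the route is rejoined.

Step 7. In acid, the N-methylene cations released from the SEM groups may alkylate the free C2 positions of the two indoles, and the hemiaminal on the indole nitrogen may collapse incompletely. The fallback separates the two cleavages and avoids cationic intermediates, setting out from 10. Dilute HCl in MeOH at rt should cleave only the C2–Si bond and give 6-bromo-3-[1-SEM-2-(1-SEM-1H-indol-3-yl)-1H-imidazol-4-yl]-1H-indole F6. Bu4NF with ethylenediamine in DMF at 80 °C should then remove both SEM groups by fluoride-triggered fragmentation, and the route is rejoined at 12.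

**Further compounds**
F1 | step 6 | 6-bromo-1H-indole | Brc1ccc2cc[nH]c2c1
F2 | step 6 | 6-bromo-1-(triisopropylsilyl)indole | CC(C)[Si](C(C)C)(C(C)C)n1ccc2ccc(Br)cc21
F3 | step 6 | 6-bromo-3-(4,4,5,5-tetramethyl-1,3,2-dioxaborolan-2-yl)-1-(triisopropylsilyl)indole | CC(C)[Si](C(C)C)(C(C)C)n1cc(B2OC(C)(C)C(C)(C)O2)c2ccc(Br)cc21
F4 | step 6 | 6-bromo-3-[1-SEM-2-(1-SEM-1H-indol-3-yl)-1H-imidazol-4-yl]-1-(triisopropylsilyl)indole | CC(C)[Si](C(C)C)(C(C)C)n1cc(-c2cn(COCC[Si](C)(C)C)c(n2)-c2cn(COCC[Si](C)(C)C)c3ccccc23)c2ccc(Br)cc21
F5 | step 1 | 2-(1H-indol-3-yl)-4,5-dihydro-1H-imidazole | C1CN=C(N1)c1c[nH]c2ccccc12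
F6 | step 7 | 6-bromo-3-[1-SEM-2-(1-SEM-1H-indol-3-yl)-1H-imidazol-4-yl]-1H-indole | Brc1ccc2c(c[nH]c2c1)-c1cn(COCC[Si](C)(C)C)c(n1)-c1cn(COCC[Si](C)(C)C)c2ccccc12
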